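**Retrosynthetic overview**
1. Target 16 ⇐ 15 by a final Schenck ene hydroperoxidation of the Δ4 alkene (gives 5α-OOH and the 4(15)-methylene).
2. 15 ⇐ 13 by α-face hydride delivery to the C8 ketone with in-flask acetylation; 13 ⇐ decalone 9 + methyl propiolate 10 (C7–C11 bond by a new enolate α-(methoxycarbonyl)vinylation).
3. 9 ⇐ hydrindanone 6 by one-carbon ring expansion: 1,2-shift of the quaternary C10 onto a carbenoid carbon, which makes ring B six-membered and places the carbonyl at C8.
4. 6 ⇐ (S)-enedione 4 (enone reduction, isobutyrylation) ⇐ 2-methylcyclopentane-1,3-dione 1 + ethyl vinyl ketone 2.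
5. Ring order: cyclopentane (from 1) → ring A by amino-acid-catalysed annulation (sets C10) → ring B by 5→6 expansion.

Assumption: positions are quoted in eudesmane numbering (C14 = methyl on C10, C15 = carbon on C4, C11–C13 = acrylate); the target is read as 3β-isobutyryloxy, 5α-hydroperoxy, 7α-H, 8β-acetoxy, 10β-methyl.

**Step 1**
Reactants: 1 2-methylcyclopentane-1,3-dione; 2 pent-1-en-3-one (ethyl vinyl ketone)
Product: 4 (7aS)-4,7a-dimethyl-2,3,7,7a-tetrahydro-1H-indene-1,5(6H)-dione, via 2-methyl-2-(3-oxopentyl)cyclopentane-1,3-dione 3 (not isolated)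
Conditions: 2 (1.5 equiv), AcOH (cat.), H2O, 75 °C; evaporate; L-phenylalanine (1.0 equiv), (1S)-(+)-CSA (0.5 equiv), DMF, 30 → 70 °C
Reagents that add atoms: none
Why: Michael addition of the acidic 1,3-dione to the enone is followed by a Hajos–Parrish–Eder–Sauer–Wiechert aldol condensation in which the L-amino acid enamine differentiates the two enantiotopic ring carbonyls and sets the quaternary carbon (future C10) as S.

**Step 2**
Reactants: 4 (7aS)-4,7a-dimethyl-2,3,7,7a-tetrahydro-1H-indene-1,5(6H)-dione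
Product: 5 (5S,7aS)-5-hydroxy-4,7a-dimethyl-2,3,5,6,7,7a-hexahydro-1H-inden-1-one
Conditions: NaBH4 (0.5 equiv), CeCl3·7H2O (1.0 equiv), MeOH, −78 °C; acetone quench
Reagents that add atoms: none
Why: Luche reduction, in which the Ce(III)/MeOH-activated 1,2-reduction of the enone should outpace reduction of the neopentyl cyclopentanone (as expected for Δ4-3,17-diketosteroids), and axial hydride attack anti to the angular methyl gives the pseudo-equatorial 3β-alcohol cis to that methyl.

**Step 3**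
Reactants: 5 (5S,7aS)-5-hydroxy-4,7a-dimethyl-2,3,5,6,7,7a-hexahydro-1H-inden-1-one
Product: 6 (5S,7aS)-4,7a-dimethyl-1-oxo-2,3,5,6,7,7a-hexahydro-1H-inden-5-yl 2-methylpropanoate
Conditions: i-PrCOCl (1.3 equiv), pyridine, DMAP (5 mol%), CH2Cl2, 0 °C
Reagents that add atoms: 2-methylpropanoyl chloride (isobutyryl chloride), CC(C)C(Cl)=O
Why: DMAP-catalysed acylation of the unhindered secondary allylic alcohol, with no change at any stereocentre.

**Step 4**
Reactants: 6 (5S,7aS)-4,7a-dimethyl-1-oxo-2,3,5,6,7,7a-hexahydro-1H-inden-5-yl 2-methylpropanoate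
Product: 9 (2S,4aR)-1,4a-dimethyl-6-oxo-2,3,4,4a,5,6,7,8-octahydronaphthalen-2-yl 2-methylpropanoate, via lithium dibromomethyl carbinolate 7 (not isolated), via chloromagnesium C8–C9 enolate 8 (not isolated)
Conditions: CH2Br2 (1.3 equiv), LiTMP (1.25 equiv), THF, −78 °C; then i-PrMgCl·LiCl (1.5 equiv), −78 → 0 °C; aq NH4Cl
Reagents that add atoms: dibromomethane, BrCBr
Why: Nozaki–Yamamoto β-oxido carbenoid ring enlargement in its magnesium-carbenoid form, where LiCHBr2 adds to the only ketone (anti to the angular methyl), Br/Mg exchange gives the carbenoid, and the more substituted, allylic quaternary C10 makes the 1,2-shift with retention so that the new CH2 becomes C9 and the carbonyl ends at C8, the hindered ester tolerating i-PrMgCl at ≤0 °C.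

**Step 5**
Reactants: 9 (2S,4aR)-1,4a-dimethyl-6-oxo-2,3,4,4a,5,6,7,8-octahydronaphthalen-2-yl 2-methylpropanoate; 10 methyl prop-2-ynoate (methyl propiolate)
Product: 13 methyl 2-[(2R,4aR,7S)-4a,8-dimethyl-7-(2-methylpropanoyloxy)-3-oxo-1,2,3,4,4a,5,6,7-octahydronaphthalen-2-yl]prop-2-enoate, via [(E)-3-methoxy-3-oxoprop-1-en-1-yl]triphenylphosphonium tetrafluoroborate 11 (not isolated), via lithium C7 enolate 12 (not isolated)
Conditions: 10, Ph3P·HBF4 (1.05 equiv), CH2Cl2, 0 °C → rt (gives 11); 9, LiHMDS (1.05 equiv), THF, −78 °C (gives 12); 12 added to 11, t-BuOH (1 equiv), −78 → 0 °C; then Et3N (0.2 equiv), rt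
Reagents that add atoms: none
Why: Proposed new method: the kinetic C7 enolate (C9 is neopentyl and is not deprotonated) should add to the carbon β to phosphorus of the vinylphosphonium salt, which is the ester α-carbon, giving a P-ylide that after proton transfer loses Ph3P by E1cB to unveil the 2-substituted acrylate, so the C7–C11 bond forms with α-regiochemistry and C7 settles by enolisation into the equatorial 7β epimer (7R); the closest known reaction types are the phosphine-catalysed α-addition of acidic N-, O- and 1,3-dicarbonyl pronucleophiles to alkynoates and the β-nitroacrylate Michael addition/HNO2 elimination, neither shown for an unstabilised ketone enolate with a stoichiometric β-phosphonioacrylate.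

**Step 6**
Reactants: 13 methyl 2-[(2R,4aR,7S)-4a,8-dimethyl-7-(2-methylpropanoyloxy)-3-oxo-1,2,3,4,4a,5,6,7-octahydronaphthalen-2-yl]prop-2-enoate
Product: 15 methyl 2-[(2R,3R,4aR,7S)-3-acetoxy-4a,8-dimethyl-7-(2-methylpropanoyloxy)-1,2,3,4,4a,5,6,7-octahydronaphthalen-2-yl]prop-2-enoate, via lithium tri-tert-butoxyaluminate of the 8β-alkoxide 14 (not isolated)
Conditions: LiAlH(Ot-Bu)3 (1.5 equiv), THF, −78 → −20 °C; then Ac2O (6 equiv), pyridine (4 equiv), DMAP (1 equiv), −20 °C → rt
Reagents that add atoms: acetic anhydride, CC(=O)OC(C)=O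
Why: Steric-approach-controlled ketone reduction with in situ acylation (reductive acetylation), in which the axial C10 methyl blocks the β (axial) trajectory so the bulky hydride enters from the α face to give the axial 8β-alkoxide cis to the side chain, which is acetylated before it can lactonise, while LiAlH(Ot-Bu)3 leaves the esters and the acrylate untouched.

**Step 7**
Reactants: 15 methyl 2-[(2R,3R,4aR,7S)-3-acetoxy-4a,8-dimethyl-7-(2-methylpropanoyloxy)-1,2,3,4,4a,5,6,7-octahydronaphthalen-2-yl]prop-2-enoate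
Product: 16 methyl 2-[(2R,3R,4aR,7S,8aS)-3-acetoxy-8a-hydroperoxy-4a-methyl-8-methylidene-7-(2-methylpropanoyloxy)decahydronaphthalen-2-yl]prop-2-enoate (target)
Conditions: O2, tetraphenylporphyrin (1 mol%), white LED, CH2Cl2, 0 °C
Reagents that add atoms: oxygen (as singlet oxygen), O=O
Why: Schenck ene reaction, in which 1O2 attacks the electron-rich tetrasubstituted Δ4 alkene from the α face (anti to the C10 methyl and the 8β-acetate) and abstracts a C15 methyl hydrogen (C3–H is deactivated by its geminal acyloxy group and C6–Hα lies in the alkene plane), giving the 5α-hydroperoxide with the 4(15)-methylene while the acrylate is inert.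

**Compound list**
1 | 2-methylcyclopentane-1,3-dione | CC1C(=O)CCC1=O | starting material
2 | pent-1-en-3-one (ethyl vinyl ketone) | CCC(=O)C=C | starting material
3 | 2-methyl-2-(3-oxopentyl)cyclopentane-1,3-dione | CCC(=O)CCC1(C)C(=O)CCC1=O | intermediate (not isolated)
4 | (7aS)-4,7a-dimethyl-2,3,7,7a-tetrahydro-1H-indene-1,5(6H)-dione | CC1=C2CCC(=O)[C@@]2(C)CCC1=O | intermediate
5 | (5S,7aS)-5-hydroxy-4,7a-dimethyl-2,3,5,6,7,7a-hexahydro-1H-inden-1-one (OH cis to the angular methyl) | CC1=C2CCC(=O)[C@@]2(C)CC[C@@H]1O | intermediate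
6 | (5S,7aS)-4,7a-dimethyl-1-oxo-2,3,5,6,7,7a-hexahydro-1H-inden-5-yl 2-methylpropanoate | CC1=C2CCC(=O)[C@@]2(C)CC[C@@H]1OC(=O)C(C)C | intermediate
7 | lithium (1S,5S,7aS)-1-(dibromomethyl)-4,7a-dimethyl-5-(2-methylpropanoyloxy)-2,3,5,6,7,7a-hexahydro-1H-inden-1-olate (CHBr2 anti to the angular methyl) | CC1=C2CC[C@@]([O-])(C(Br)Br)[C@@]2(C)CC[C@@H]1OC(=O)C(C)C.[Li+] | intermediate (not isolated)
8 | chloromagnesium enolate of 9 (C8=C9 enolate) | CC1=C2CCC(O[Mg]Cl)=C[C@@]2(C)CC[C@@H]1OC(=O)C(C)C | intermediate (not isolated)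
9 | (2S,4aR)-1,4a-dimethyl-6-oxo-2,3,4,4a,5,6,7,8-octahydronaphthalen-2-yl 2-methylpropanoate (3β-isobutyryloxy-11,12,13-trinoreudesm-4-en-8-one) | CC1=C2CCC(=O)C[C@@]2(C)CC[C@@H]1OC(=O)C(C)C | intermediate
10 | methyl prop-2-ynoate (methyl propiolate) | C#CC(=O)OC | starting material
11 | [(E)-3-methoxy-3-oxoprop-1-en-1-yl]triphenylphosphonium tetrafluoroborate | COC(=O)/C=C/[P+](c1ccccc1)(c1ccccc1)c1ccccc1.F[B-](F)(F)F | intermediate (not isolated)
12 | lithium enolate of 9 (C7=C8 enolate) | CC1=C2CC=C(O[Li])C[C@@]2(C)CC[C@@H]1OC(=O)C(C)C | intermediate (not isolated)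
13 | methyl 2-[(2R,4aR,7S)-4a,8-dimethyl-7-(2-methylpropanoyloxy)-3-oxo-1,2,3,4,4a,5,6,7-octahydronaphthalen-2-yl]prop-2-enoate (7α-H, 8-oxo) | C=C(C(=O)OC)[C@H]1CC2=C(C)[C@@H](OC(=O)C(C)C)CC[C@]2(C)CC1=O | intermediate
14 | lithium tri-tert-butoxyaluminate of the 8β-alkoxide of 13 | C=C(C(=O)OC)[C@H]1CC2=C(C)[C@@H](OC(=O)C(C)C)CC[C@]2(C)C[C@H]1O[Al-](OC(C)(C)C)(OC(C)(C)C)OC(C)(C)C.[Li+] | intermediate (not isolated)
15 | methyl 2-[(2R,3R,4aR,7S)-3-acetoxy-4a,8-dimethyl-7-(2-methylpropanoyloxy)-1,2,3,4,4a,5,6,7-octahydronaphthalen-2-yl]prop-2-enoate (8β-OAc) | C=C(C(=O)OC)[C@H]1CC2=C(C)[C@@H](OC(=O)C(C)C)CC[C@]2(C)C[C@H]1OC(C)=O | intermediate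
16 | methyl 2-[(2R,3R,4aR,7S,8aS)-3-acetoxy-8a-hydroperoxy-4a-methyl-8-methylidene-7-(2-methylpropanoyloxy)decahydronaphthalen-2-yl]prop-2-enoate | C=C(C(=O)OC)[C@H]1C[C@@]2(OO)C(=C)[C@@H](OC(=O)C(C)C)CC[C@]2(C)C[C@H]1OC(C)=O | target

**Totals**
Total step count: 7. Longest linear sequence: 7 steps (1 + 2 → 16).

**Three steps most likely to fail, with fallbacks**

Step 5 (the new α-(methoxycarbonyl)vinylation). The enolate may attack at oxygen, add at the phosphorus-bearing carbon to give the linear β-adduct, or the product may isomerise to the conjugated alkylidene ketone. The fallback uses known chemistry, a β-nitroacrylate as α-acrylate cation equivalent, and sets out from 9 and comes back at 13. Commercial methyl acrylate (C=CC(=O)OC) is treated with N2O4/I2 in ether to give methyl 2-iodo-3-nitropropanoate F1. Sodium acetate eliminates HI to give methyl (E)-3-nitroprop-2-enoate F2. The lithium enolate 12 of 9 adds to F2 at −78 °C at the carbon α to the ester to give the nitro ester methyl 2-[(4aR,7S)-4a,8-dimethyl-7-(2-methylpropanoyloxy)-3-oxo-1,2,3,4,4a,5,6,7-octahydronaphthalen-2-yl]-3-nitropropanoate F3 as an epimer mixture. Et3N then eliminates nitrous acid and equilibrates C7, giving 13.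

Step 4 (ring expansion). The CH2 carbon C7 may migrate instead of C10 (giving the 9-oxo isomer), the alkoxide may close to a bromo-epoxide, or the Grignard may attack the ester. The fallback replaces the anionic carbenoid shift by a cationic halohydrin semipinacol, whose migratory preference follows cation-stabilising ability; it sets out from 6 and comes back at 9. LiCH2I (CH2I2, MeLi·LiBr, THF, −78 °C, cold AcOH quench) adds to the ketone to give the iodohydrin (1S,5S,7aS)-1-hydroxy-1-(iodomethyl)-4,7a-dimethyl-2,3,5,6,7,7a-hexahydro-1H-inden-5-yl 2-methylpropanoate F4. AgBF4 in CH2Cl2 at 0 °C then ionises the C–I bond with concerted migration of the tertiary allylic C10 to give 9.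

Step 2 (chemoselective Luche reduction). The cyclopentanone may be reduced as fast as the hindered tetrasubstituted enone. The fallback masks the cyclopentanone first by installing the ring-expansion carbon, so the enone is the only carbonyl left; it sets out from 4 and comes back at 7. Preformed LiCHBr2 (CH2Br2, LDA, THF/Et2O, −95 °C) adds to the saturated ketone of 4 to give (1S,7aS)-1-(dibromomethyl)-1-hydroxy-4,7a-dimethyl-1,2,3,6,7,7a-hexahydro-5H-inden-5-one F5. Luche reduction gives (1S,5S,7aS)-1-(dibromomethyl)-4,7a-dimethyl-2,3,5,6,7,7a-hexahydro-1H-indene-1,5-diol F6. Isobutyryl chloride/pyridine acylates only the secondary allylic hydroxyl to give (1S,5S,7aS)-1-(dibromomethyl)-1-hydroxy-4,7a-dimethyl-2,3,5,6,7,7a-hexahydro-1H-inden-5-yl 2-methylpropanoate F7. LiHMDS (1 equiv) converts F7 into alkoxide 7, which continues with i-PrMgCl·LiCl as in step 4.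

**Further compounds**
F1 | step 5 | methyl 2-iodo-3-nitropropanoate (racemic) | COC(=O)C(I)C[N+](=O)[O-]
F2 | step 5 | methyl (E)-3-nitroprop-2-enoate | COC(=O)/C=C/[N+](=O)[O-]
F3 | step 5 | methyl 2-[(4aR,7S)-4a,8-dimethyl-7-(2-methylpropanoyloxy)-3-oxo-1,2,3,4,4a,5,6,7-octahydronaphthalen-2-yl]-3-nitropropanoate (epimers at the two new centres) | COC(=O)C(C[N+](=O)[O-])C1CC2=C(C)[C@@H](OC(=O)C(C)C)CC[C@]2(C)CC1=O
F4 | step 4 | (1S,5S,7aS)-1-hydroxy-1-(iodomethyl)-4,7a-dimethyl-2,3,5,6,7,7a-hexahydro-1H-inden-5-yl 2-methylpropanoate | CC1=C2CC[C@@](O)(CI)[C@@]2(C)CC[C@@H]1OC(=O)C(C)C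
F5 | step 2 | (1S,7aS)-1-(dibromomethyl)-1-hydroxy-4,7a-dimethyl-1,2,3,6,7,7a-hexahydro-5H-inden-5-one | CC1=C2CC[C@@](O)(C(Br)Br)[C@@]2(C)CCC1=O
F6 | step 2 | (1S,5S,7aS)-1-(dibromomethyl)-4,7a-dimethyl-2,3,5,6,7,7a-hexahydro-1H-indene-1,5-diol | CC1=C2CC[C@@](O)(C(Br)Br)[C@@]2(C)CC[C@@H]1O
F7 | step 2 | (1S,5S,7aS)-1-(dibromomethyl)-1-hydroxy-4,7a-dimethyl-2,3,5,6,7,7a-hexahydro-1H-inden-5-yl 2-methylpropanoate | CC1=C2CC[C@@](O)(C(Br)Br)[C@@]2(C)CC[C@@H]1OC(=O)C(C)C
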